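The plan rests on opening ring C of the upper, ent-configured flavan unit at O1–C2 and at the C3–O bond, which leads back to a Z-1,1,3-triarylpropene. The feature exploited is that ring B on C2, the hydroxyl on C3 and ring D on C4 all lie on one face of ring C. A cis-epoxide across C2=C3, opened at benzylic C2 with inversion by the ring A phenol oxygen on C8a, delivers exactly this array. One operation therefore forms C3–O and O1–C2, closes ring C and sets C2 and C3 against the existing C4 methine. The precursor bears a silylated C8a phenol, benzylated rings A and B, and perbenzylated epicatechin bound through C8'.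

Key step: step 9

Remarks (labels and chemistry)
- Labels: the upper flavan unit has rings A (phloroglucinol), C (pyran) and B (catechol) and unprimed atoms. The lower unit has rings D, F and E and primed atoms. Bn = benzyl, TBS = tert-butyldimethylsilyl.
- Reading of the target: the upper unit is 2S,3S,4R, with ring B, 3-OH and ring D all cis (ent-epicatechin series, 4β bond to C8'), so it must be built de novo. The lower unit is 2'R,3'R,4'S (2',3'-cis, 3',4'-trans, i.e. epicatechin-4β-ol).
- CIP note: the geometry at C4 never changes once it is formed. Its descriptor reads S while ring A carries the silyloxy group (ring A then outranks ring D) and R once the silicon is gone.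
- Assumption: the two C4 epimers formed in the fragment union are separable on silica gel, because they are diastereomers.
- Catalyst of the key step: the D-glucose-derived spiro-oxazolidinone ketone C1[C@H]2OC(C)(C)O[C@H]2C(=O)[C@@]3(CN(c4ccc(C)cc4)C(=O)O3)O1. It is a known organocatalyst made from D-glucose and 4-toluidine, and its preparation is not counted.

Step 1
Reactants: 1 2,4,6-trihydroxybenzaldehyde
Product: 2 2,4-bis(benzyloxy)-6-hydroxybenzaldehyde
Conditions: BnBr (2.05 equiv), K2CO3 (2.1 equiv), DMF, 0 °C → rt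
Reagents that add atoms: benzyl bromide, BrCc1ccccc1
Why: Williamson etherification under carbonate control: the 4-hydroxyl and one ortho hydroxyl are alkylated, while the remaining ortho hydroxyl is locked in a hydrogen bond to the formyl oxygen and stays free when only two equivalents of halide are offered.

Step 2
Reactants: 2 2,4-bis(benzyloxy)-6-hydroxybenzaldehyde
Product: 3 2,4-bis(benzyloxy)-6-(tert-butyldimethylsilyloxy)benzaldehyde
Conditions: TBSCl, imidazole, DMAP (cat.), DMF, rt
Reagents that add atoms: tert-butyldimethylsilyl chloride, CC(C)(C)[Si](C)(C)Cl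
Why: Imidazole-promoted O-silylation; capping the phenol already here keeps a free ortho hydroxyl out of the later acid step (no chromene or flavylium formation by attack on the alkyne) and keeps the aldehyde electrophilic, and TBS is chosen over a larger silyl group because ring A flanks the alkene face that has to be oxidised in step 9.

Step 3
Reactants: 4 3,4-bis(benzyloxy)benzaldehyde
Product: 5 4-ethynyl-1,2-bis(benzyloxy)benzene
Conditions: dimethyl (1-diazo-2-oxopropyl)phosphonate, K2CO3, MeOH–THF, rt
Reagents that add atoms: dimethyl (1-diazo-2-oxopropyl)phosphonate, CC(=O)C(=[N+]=[N-])P(=O)(OC)OC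
Why: Ohira–Bestmann homologation (Seyferth–Gilbert type): methanolysis frees the diazomethylphosphonate anion, which adds to the aldehyde, loses phosphate and nitrogen and gives the terminal alkyne by a 1,2-hydride shift in the alkylidene carbene, under conditions harmless to aryl benzyl ethers.

Step 4
Reactants: 5 4-ethynyl-1,2-bis(benzyloxy)benzene; 3 2,4-bis(benzyloxy)-6-(tert-butyldimethylsilyloxy)benzaldehyde
Product: 7 racemic 1-[2,4-bis(benzyloxy)-6-(TBS-oxy)phenyl]-3-[3,4-bis(benzyloxy)phenyl]prop-2-yn-1-ol, via lithium acetylide 6 (not isolated)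
Conditions: n-BuLi (1.0 equiv per 5), THF, −78 °C; then 3, −78 → −40 °C; AcOH quench at −78 °C
Reagents that add atoms: none
Why: 1,2-Addition of a lithium acetylide to an aromatic aldehyde; the carbinol centre is formed racemic on purpose because it is ionised in step 7, and the cold acidic quench prevents O-to-O silyl migration from the neighbouring phenol oxygen to the alkoxide.

Step 5
Reactants: 8 (−)-epicatechin
Product: 9 5,7,3',4'-tetra-O-benzyl-(−)-epicatechin (2R,3R)
Conditions: BnBr (4.4 equiv), K2CO3, DMF, 0 °C → rt, Ar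
Reagents that add atoms: benzyl bromide, BrCc1ccccc1
Why: Williamson etherification in which carbonate deprotonates only the four phenols, so the secondary alcohol is left alone and, at or below room temperature under argon, the (2R,3R) configuration of the natural product is kept.

Step 6
Reactants: 9 5,7,3',4'-tetra-O-benzyl-(−)-epicatechin
Product: 10 3,5,7,3',4'-penta-O-benzyl-(−)-epicatechin (2R,3R)
Conditions: NaH, BnBr, Bu4NI (cat.), THF–DMF, 0 °C → rt
Reagents that add atoms: benzyl bromide, BrCc1ccccc1
Why: Williamson etherification of the secondary alkoxide; with all phenols capped the pyran ring cannot open to a quinone methide, so the strong base does not epimerise C2, and the ether distinguishes this oxygen from the C3 hydroxyl that step 9 will liberate.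

Step 7
Reactants: 7 racemic propargylic alcohol; 10 penta-O-benzyl-(−)-epicatechin
Product: 11 8'-propargylated flavan, (4S)-alkyne (C4 bears ring A, ring D, H and the arylalkynyl group; 2'R,3'R)
Conditions: Sc(OTf)3 (10 mol %), 10 (3 equiv, excess recovered), 4 Å molecular sieves, CH2Cl2–MeCN (10:1), −40 → −10 °C; chromatographic separation of the C4 epimers
Reagents that add atoms: none
Why: Friedel–Crafts propargylation: the Lewis acid ionises the carbinol to a ring A-stabilised propargylic cation that is captured by C8' of 10, the most nucleophilic position of ring D and more open than C6', which is wedged between two benzyloxy groups; the new C4 centre is not under reagent control, but since 10 is a single enantiomer the two C4 epimers are diastereomers, so the (S)-epimer is secured by chromatography and its configuration is checked after ring closure through the H2–H3–H4 coupling and NOE pattern.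

Step 8
Reactants: 11 (4S)-alkyne
Product: 12 (4S,Z)-1,1,3-triarylpropene (Z C2=C3; TBS on O8a; 2'R,3'R)
Conditions: H2 (1 atm), Pd/CaCO3/Pb(OAc)2, quinoline, EtOAc, rt, stopped after one equivalent of H2, light excluded
Reagents that add atoms: none
Why: Lindlar-type semihydrogenation: both hydrogens come from the poisoned palladium surface onto one side of the alkyne, which fixes the Z geometry, and the lead- and quinoline-poisoned catalyst leaves the benzyl ethers, the silyl ether and C4 untouched.

Step 9
Reactants: 12 (4S,Z)-1,1,3-triarylpropene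
Product: 15 all-cis nona-O-benzyl 4-arylflavan-3-ol dimer (2S,3S,4R; 2'R,3'R; free 3-OH), via silylated cis-epoxide 13 (not isolated), via phenolic cis-epoxide 14 (not isolated)
Conditions: (a) D-glucose-derived N-(4-tolyl)oxazolidinone ketone (0.3 equiv), KHSO5 (as 2KHSO5·KHSO4·K2SO4), K2CO3, Bu4NHSO4 (cat.), DME–CH2(OMe)2/aq. K2CO3–AcOH buffer (pH 8), −10 → 0 °C, cold extractive work-up, no chromatography; (b) Bu4NF–AcOH (1:1), THF, 0 °C; (c) PPTS (10 mol %), CH2Cl2, −20 → 0 °C
Reagents that add atoms: potassium peroxymonosulfate, [K+].[O-]S(=O)(=O)OO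
Why: KHSO5 converts the ketone into a chiral dioxirane that hands one oxygen to C2=C3 in a single concerted spiro transition state, so the Z geometry reappears as the cis-epoxide 13; buffered fluoride then uncovers the C8a phenol (14), whose oxygen displaces the epoxide oxygen from C2 from the rear under weak-acid assistance. Both halves are known reaction types, namely the Shi epoxidation of cis-β-substituted styrenes with oxazolidinone ketones and the cyclisation of 1-(2-hydroxyaryl)-3-arylpropene oxides to flavan-3-ols. Ring C closes in the 6-endo-tet mode through O1–C2, the rival being 5-exo-tet attack at C3 to a 2,3-dihydrobenzofuran. C3 (S) is set by the face of oxygen transfer, which the catalyst controls: the D-glucose series makes the benzylic carbon of cis-β-alkylstyrene oxides R, which corresponds to the (2R,3S)-epoxide wanted here, and in the allylic-strain-locked conformer with C4–H in the alkene plane this is the face next to ring A and away from the bulkier ring D flavan block, so substrate and catalyst should reinforce each other. C2 (S) is set by inversion in the ring closure, and a cis-epoxide opened with inversion places ring B cis to O3 and hence cis to ring D as well. The step needs endo over exo opening and O1–C2 bond making that keeps pace with C2–O cleavage; the para-benzyloxy group of ring B lowers the barrier at C2, the diarylmethyl group screens C3, and the low temperature, the weak acid and the intramolecular phenol should keep a free benzylic cation from forming.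

Step 10
Reactants: 15 all-cis nona-O-benzyl dimer
Product: 16 4'β-hydroxy nona-O-benzyl dimer (2S,3S,4R; 2'R,3'R,4'S)
Conditions: DDQ (1.2 equiv), CH2Cl2–H2O (18:1), 0 °C → rt
Reagents that add atoms: water, O
Why: DDQ benzylic oxidation of a benzylated flavan-3-ol: hydride abstraction from the accessible C4' methylene gives a cation stabilised by O5', O7' and O1' of ring D, which water captures from the face opposite the 3'-benzyloxy group and ring E to give the 3',4'-trans (4'S) alcohol, whereas the upper C4–H is tertiary, buried between ring D and the 5-benzyloxy group, and cannot reach a planar cation.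

Step 11
Reactants: 16 4'β-hydroxy nona-O-benzyl dimer
Product: 17 target, ent-epicatechin-(4β→8)-epicatechin-4β-ol (2S,3S,4R; 2'R,3'R,4'S)
Conditions: H2 (1 atm), Pd(OH)2/C, THF–H2O (10:1), rt; filtration under N2, cold concentration, lyophilisation
Reagents that add atoms: none
Why: Catalytic hydrogenolysis of the nine O-benzyl groups; under neutral conditions benzyl ethers are cleaved faster than the ring C–O bonds, the C4–C8' bond or the secondary C4' carbinol, the alcohol-free aqueous THF medium prevents exchange of the labile 4'-hydroxyl, and no stereocentre is touched.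

Compound list
1 | 2,4,6-trihydroxybenzaldehyde | O=Cc1c(O)cc(O)cc1O | starting material
2 | 2,4-bis(benzyloxy)-6-hydroxybenzaldehyde | O=Cc1c(O)cc(OCc9ccccc9)cc1OCc9ccccc9 | intermediate
3 | 2,4-bis(benzyloxy)-6-(tert-butyldimethylsilyloxy)benzaldehyde | O=Cc1c(O[Si](C)(C)C(C)(C)C)cc(OCc9ccccc9)cc1OCc9ccccc9 | intermediate
4 | 3,4-bis(benzyloxy)benzaldehyde | O=Cc1ccc(OCc2ccccc2)c(OCc2ccccc2)c1 | starting material
5 | 4-ethynyl-1,2-bis(benzyloxy)benzene | C#Cc1ccc(OCc9ccccc9)c(OCc9ccccc9)c1 | intermediate
6 | lithium [3,4-bis(benzyloxy)phenyl]acetylide (not isolated) | [Li]C#Cc1ccc(OCc9ccccc9)c(OCc9ccccc9)c1 | intermediate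
7 | racemic 1-[2,4-bis(benzyloxy)-6-(TBS-oxy)phenyl]-3-[3,4-bis(benzyloxy)phenyl]prop-2-yn-1-ol | OC(C#Cc1ccc(OCc9ccccc9)c(OCc9ccccc9)c1)c1c(O[Si](C)(C)C(C)(C)C)cc(OCc9ccccc9)cc1OCc9ccccc9 | intermediate
8 | (−)-epicatechin (2R,3R) | O[C@@H]1Cc2c(O)cc(O)cc2O[C@@H]1c1ccc(O)c(O)c1 | starting material
9 | 5,7,3',4'-tetra-O-benzyl-(−)-epicatechin (2R,3R) | O[C@@H]1Cc2c(OCc9ccccc9)cc(OCc9ccccc9)cc2O[C@@H]1c1ccc(OCc9ccccc9)c(OCc9ccccc9)c1 | intermediate
10 | 3,5,7,3',4'-penta-O-benzyl-(−)-epicatechin (2R,3R) | c9ccccc9CO[C@@H]1Cc2c(OCc9ccccc9)cc(OCc9ccccc9)cc2O[C@@H]1c1ccc(OCc9ccccc9)c(OCc9ccccc9)c1 | intermediate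
11 | 8-{(1S)-1-[2,4-bis(benzyloxy)-6-(TBS-oxy)phenyl]-3-[3,4-bis(benzyloxy)phenyl]prop-2-yn-1-yl}-penta-O-benzyl-(−)-epicatechin (C4 S; 2'R,3'R) | CC(C)(C)[Si](C)(C)Oc1cc(OCc9ccccc9)cc(OCc9ccccc9)c1[C@@H](C#Cc1ccc(OCc9ccccc9)c(OCc9ccccc9)c1)c1c(OCc9ccccc9)cc(OCc9ccccc9)c2c1O[C@H](c1ccc(OCc9ccccc9)c(OCc9ccccc9)c1)[C@H](OCc9ccccc9)C2 | intermediate
12 | 8-{(1S,2Z)-1-[2,4-bis(benzyloxy)-6-(TBS-oxy)phenyl]-3-[3,4-bis(benzyloxy)phenyl]prop-2-en-1-yl}-penta-O-benzyl-(−)-epicatechin (key-step precursor; C4 S, Z alkene; 2'R,3'R) | CC(C)(C)[Si](C)(C)Oc1cc(OCc9ccccc9)cc(OCc9ccccc9)c1[C@@H](/C=C\c1ccc(OCc9ccccc9)c(OCc9ccccc9)c1)c1c(OCc9ccccc9)cc(OCc9ccccc9)c2c1O[C@H](c1ccc(OCc9ccccc9)c(OCc9ccccc9)c1)[C@H](OCc9ccccc9)C2 | intermediate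
13 | silylated cis-epoxide of 12 (C2 R, C3 S, C4 S; not isolated) | CC(C)(C)[Si](C)(C)Oc1cc(OCc9ccccc9)cc(OCc9ccccc9)c1[C@@H]([C@@H]3O[C@@H]3c1ccc(OCc9ccccc9)c(OCc9ccccc9)c1)c1c(OCc9ccccc9)cc(OCc9ccccc9)c2c1O[C@H](c1ccc(OCc9ccccc9)c(OCc9ccccc9)c1)[C@H](OCc9ccccc9)C2 | intermediate
14 | phenolic cis-epoxide, free O8a–H (C2 R, C3 S, C4 R by CIP with unchanged geometry; not isolated) | Oc1cc(OCc9ccccc9)cc(OCc9ccccc9)c1[C@@H]([C@@H]3O[C@@H]3c1ccc(OCc9ccccc9)c(OCc9ccccc9)c1)c1c(OCc9ccccc9)cc(OCc9ccccc9)c2c1O[C@H](c1ccc(OCc9ccccc9)c(OCc9ccccc9)c1)[C@H](OCc9ccccc9)C2 | intermediate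
15 | all-cis nona-O-benzyl 4-arylflavan-3-ol dimer, free 3-OH (2S,3S,4R; 2'R,3'R) | c9ccccc9COc1cc(OCc9ccccc9)c2c(c1)O[C@@H](c1ccc(OCc9ccccc9)c(OCc9ccccc9)c1)[C@@H](O)[C@H]2c1c(OCc9ccccc9)cc(OCc9ccccc9)c2c1O[C@H](c1ccc(OCc9ccccc9)c(OCc9ccccc9)c1)[C@H](OCc9ccccc9)C2 | intermediate
16 | 4'β-hydroxy nona-O-benzyl dimer (2S,3S,4R; 2'R,3'R,4'S) | c9ccccc9COc1cc(OCc9ccccc9)c2c(c1)O[C@@H](c1ccc(OCc9ccccc9)c(OCc9ccccc9)c1)[C@@H](O)[C@H]2c1c(OCc9ccccc9)cc(OCc9ccccc9)c2c1O[C@H](c1ccc(OCc9ccccc9)c(OCc9ccccc9)c1)[C@H](OCc9ccccc9)[C@H]2O | intermediate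
17 | CNP0114173.1, ent-epicatechin-(4β→8)-epicatechin-4β-ol (2S,3S,4R; 2'R,3'R,4'S) | Oc1cc(O)c2c(c1)O[C@@H](c1ccc(O)c(O)c1)[C@@H](O)[C@H]2c1c(O)cc(O)c2c1O[C@H](c1ccc(O)c(O)c1)[C@H](O)[C@H]2O | target

Total step count: 11.
Longest linear sequence: 8 steps (steps 1, 2, 4, 7, 8, 9, 10 and 11, from 1).

Steps most likely to fail

Step 9 (key step).
- What may go wrong: oxygen transfer to a Z-alkene that is screened on both faces may be slow and poorly face-selective. The electron-rich rings may be oxidised in competition. The very labile para-alkoxyaryl epoxide may ionise at C2, or be hydrolysed, before O1 attacks, which erodes the configuration at C2.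
- Fallback (sets out from 12, returns at 15): the direct cis relationship is given up and reached by way of a ketone. Catalytic I2 under visible light turns 12 into the strain-free E-alkene F1. As a trans-disubstituted styrene, F1 belongs to the best substrate class of the D-fructose-derived diacetonide ketone with KHSO5, which should give the silylated (2R,3R)-trans-epoxide F2. Bu4NF–AcOH frees the phenolic trans-epoxide F3, which closes 6-endo under PPTS to the 2,3-trans-3,4-trans flavan-3-ol F4. F4 is an all-equatorial product on which the invertive and the cationic pathway converge. Dess–Martin oxidation gives the flavan-3-one F5. LiBH(s-Bu)3 at −78 °C then adds hydride from the face opposite rings B and D, which are cis to each other, and so returns the all-cis alcohol 15.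

Step 10.
- What may go wrong: hydride may be abstracted from the upper unit (the diaryl methine C4–H or C2–H) instead of C4'. The new carbinol may also be oxidised further to the 4'-ketone.
- Fallback (sets out from 15, returns at 16): the upper unit is switched off electronically during the oxidation. Dess–Martin periodinane oxidises the only free hydroxyl of 15 to the flavan-3-one F6 (the same ketone as F5). A carbonyl group next to C2 and C4 makes cations at both positions prohibitive, so DDQ and water can act only at C4' and should give the 4'β-hydroxy flavan-3-one F7. Excess LiBH(s-Bu)3 at −78 °C then restores the all-cis C3 alcohol from the open face and gives 16.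

Step 7.
- What may go wrong: the planar cation may show no facial preference, so that much material is lost as the wrong C4 epimer or the epimers resist separation. Attack may leak to C6' or to the alkyne terminus (allene formation), and multiple alkylation may occur.
- Fallback (sets out from 2 and 6, returns at 11): the free cation is replaced by a catalyst-bound ortho-quinone methide. Two equivalents of 6 add to the unprotected aldehyde 2 to give the ortho-hydroxy propargylic alcohol F8. A chiral BINOL-derived phosphoric acid of the 3,3'-bis(2,4,6-triisopropylphenyl) type is used, in the enantiomer that forms the matched pair with 10. It dehydrates F8 to the hydrogen-bonded alkynyl ortho-quinone methide F9. Conjugate arylation of F9 by C8' of 10 takes place inside the chiral complex and should give the phenolic alkyne F10 with catalyst control at C4. TBSCl and imidazole silylate the only free hydroxyl and give 11.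

Further compounds
F1 | step 9 | (4S,E)-1,1,3-triarylpropene, E isomer of 12 | CC(C)(C)[Si](C)(C)Oc1cc(OCc9ccccc9)cc(OCc9ccccc9)c1[C@@H](/C=C/c1ccc(OCc9ccccc9)c(OCc9ccccc9)c1)c1c(OCc9ccccc9)cc(OCc9ccccc9)c2c1O[C@H](c1ccc(OCc9ccccc9)c(OCc9ccccc9)c1)[C@H](OCc9ccccc9)C2
F2 | step 9 | silylated trans-epoxide (C2 R, C3 R, C4 S) | CC(C)(C)[Si](C)(C)Oc1cc(OCc9ccccc9)cc(OCc9ccccc9)c1[C@@H]([C@H]3O[C@@H]3c1ccc(OCc9ccccc9)c(OCc9ccccc9)c1)c1c(OCc9ccccc9)cc(OCc9ccccc9)c2c1O[C@H](c1ccc(OCc9ccccc9)c(OCc9ccccc9)c1)[C@H](OCc9ccccc9)C2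
F3 | step 9 | phenolic trans-epoxide (C2 R, C3 R, C4 R by CIP with unchanged geometry) | Oc1cc(OCc9ccccc9)cc(OCc9ccccc9)c1[C@@H]([C@H]3O[C@@H]3c1ccc(OCc9ccccc9)c(OCc9ccccc9)c1)c1c(OCc9ccccc9)cc(OCc9ccccc9)c2c1O[C@H](c1ccc(OCc9ccccc9)c(OCc9ccccc9)c1)[C@H](OCc9ccccc9)C2
F4 | step 9 | 2,3-trans-3,4-trans nona-O-benzyl 4-arylflavan-3-ol dimer (2S,3R,4R; 2'R,3'R) | c9ccccc9COc1cc(OCc9ccccc9)c2c(c1)O[C@@H](c1ccc(OCc9ccccc9)c(OCc9ccccc9)c1)[C@H](O)[C@H]2c1c(OCc9ccccc9)cc(OCc9ccccc9)c2c1O[C@H](c1ccc(OCc9ccccc9)c(OCc9ccccc9)c1)[C@H](OCc9ccccc9)C2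
F5 | step 9 | nona-O-benzyl 4-arylflavan-3-one dimer (2S,4R; 2'R,3'R) | c9ccccc9COc1cc(OCc9ccccc9)c2c(c1)O[C@@H](c1ccc(OCc9ccccc9)c(OCc9ccccc9)c1)C(=O)[C@H]2c1c(OCc9ccccc9)cc(OCc9ccccc9)c2c1O[C@H](c1ccc(OCc9ccccc9)c(OCc9ccccc9)c1)[C@H](OCc9ccccc9)C2
F6 | step 10 | nona-O-benzyl 4-arylflavan-3-one dimer (2S,4R; 2'R,3'R), identical with F5 | c9ccccc9COc1cc(OCc9ccccc9)c2c(c1)O[C@@H](c1ccc(OCc9ccccc9)c(OCc9ccccc9)c1)C(=O)[C@H]2c1c(OCc9ccccc9)cc(OCc9ccccc9)c2c1O[C@H](c1ccc(OCc9ccccc9)c(OCc9ccccc9)c1)[C@H](OCc9ccccc9)C2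
F7 | step 10 | 4'β-hydroxy nona-O-benzyl 4-arylflavan-3-one dimer (2S,4R; 2'R,3'R,4'S) | c9ccccc9COc1cc(OCc9ccccc9)c2c(c1)O[C@@H](c1ccc(OCc9ccccc9)c(OCc9ccccc9)c1)C(=O)[C@H]2c1c(OCc9ccccc9)cc(OCc9ccccc9)c2c1O[C@H](c1ccc(OCc9ccccc9)c(OCc9ccccc9)c1)[C@H](OCc9ccccc9)[C@H]2O
F8 | step 7 | racemic 1-[2,4-bis(benzyloxy)-6-hydroxyphenyl]-3-[3,4-bis(benzyloxy)phenyl]prop-2-yn-1-ol | OC(C#Cc1ccc(OCc9ccccc9)c(OCc9ccccc9)c1)c1c(O)cc(OCc9ccccc9)cc1OCc9ccccc9
F9 | step 7 | alkynyl ortho-quinone methide of ring A | O=C1C=C(OCc9ccccc9)C=C(OCc9ccccc9)C1=CC#Cc1ccc(OCc9ccccc9)c(OCc9ccccc9)c1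
F10 | step 7 | phenolic alkyne, desilyl analogue of 11 (C4 R by CIP, same geometry as in 11; 2'R,3'R) | Oc1cc(OCc9ccccc9)cc(OCc9ccccc9)c1[C@@H](C#Cc1ccc(OCc9ccccc9)c(OCc9ccccc9)c1)c1c(OCc9ccccc9)cc(OCc9ccccc9)c2c1O[C@H](c1ccc(OCc9ccccc9)c(OCc9ccccc9)c1)[C@H](OCc9ccccc9)C2
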